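The runs come from a simulation on assumed constants, noise included.

You cannot read either flask off the runs: maple at 0 °C lies below and cedar at 25 °C lies above every run temperature.

| setting | south-west | west | south-east | maple | cedar |
|---|---|---|---|---|---|
| substrate | 0.40 M | 0.40 M | 0.60 M | 0.40 M | 0.40 M |
| first nucleophile | 1.6 M | 1.6 M | 1.6 M | 1.60 M | 1.60 M |
| second nucleophile | 0.30 M | 0.45 M | 0.60 M | 0.600 M | 0.600 M |
| temperature | 6 °C | 20 °C | 6 °C | 0 °C | 25 °C |
| remark | run made earlier | run made earlier | run made earlier |  |  |
| time |  |  |  | 8.0 min | 8.0 min |

| run | time / min | target / % | substrate / % |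
|---|---|---|---|
| south-west | 0.833 | 1.7 | 97.6 |
| south-west | 2.00 | 5.1 | 89.8 |
| south-west | 4.00 | 11.3 | 81.7 |
| south-west | 10.0 | 25.8 | 59.0 |
| west | 1.00 | 12.1 | 80.9 |
| west | 2.00 | 22.8 | 62.0 |
| west | 3.00 | 30.8 | 49.6 |
| west | 4.00 | 32.8 | 37.2 |
| south-east | 0.833 | 1.4 | 97.5 |
| south-east | 2.00 | 5.2 | 89.6 |
| south-east | 4.00 | 11.9 | 80.2 |
| south-east | 10.0 | 20.6 | 57.5 |

(readings scatter by 1 percentage point)



1. the flask with the highest amount of target, in percent of the substrate charged ("all alike" if they lie within 1.5 percentage points) (maple / cedar / all alike)
2. final target, as a percentage of the substrate charged, in maple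
3. final target, as a percentage of the substrate charged, in cedar

South-west and south-east keep 59.0 % and 57.5 % of their substrate at 10.0 min, from different charges, so the loss looks first-order and can be counted in decades, that is, powers of ten. In decades per minute the last readings give 0.0229 /min in south-west and 0.107 /min in west, so one decade in that rate takes 20.9 K of warming, as far as these readings show.

Carrying this line outward, I put maple's decade rate, the powers of ten of substrate lost per minute at its temperature, at 0.0118 /min and cedar's at 0.186 /min. Over 8.0 min, maple then keeps 80.4 % of its substrate and cedar 3.23 %.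

Target per substrate lost (the selectivity) reads 0.601 in south-east at 4.00 min, where the loss matches the one I reckon for maple. It reads 0.522 at the last reading of west, which is closer to cedar in temperature than south-west, although west has lost less substrate at that reading than I reckon for cedar. Assuming that these two ratios carry over, I reckon 11.8 % of target in maple and 50.5 % in cedar.

The forecast also names cedar as the flask with most target, with 10 % in maple, but it gives cedar 14 %, less than mine, holding that there "target peaks early, then is eaten" and that depletion of nucleophile could preserve more of it. The simulation gives cedar as the flask with most target, with 10.8 % in maple and 50.2 % in cedar.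

    substrate ⇌ intermediate (K = 0.230, k = 0.00680 /s, Ea = 77.0 kJ/mol, ΔH = 1.00 kJ/mol)
    first nucleophile + intermediate → target (k = 0.0760 /M/s, Ea = 47.0 kJ/mol)
    second nucleophile + intermediate → other capture product (k = 0.0920 /M/s, Ea = 50.0 kJ/mol)
    2 second nucleophile → self-condensation product (k = 0.0110 /M/s, Ea = 46.0 kJ/mol)
    substrate + target → side product (k = 0.0110 /M/s, Ea = 57.0 kJ/mol)
    (constants at 25 °C)

In maple, the forward step from substrate to intermediate alone gives substrate a half-life of 29 min at 8.00 min, longer than the run itself, and the decade rate gives 25.5 min; 82.5 % of the substrate stands in maple at 8.00 min. Read at 30 min instead, maple should keep 44.3 % of its substrate by its decade rate, and the simulation holds 43.8 % there, beside 28.9 % target.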